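- After 4.00 h, Saturday's run had made 67.6% product, or 4.51 turnovers (product made per catalyst charged), and Friday's run 48.1%, or 9.62 turnovers.

| flask | substrate | coupling partner | scavenger | free catalyst | remark | time |
|---|---|---|---|---|---|---|
| Saturday's | 0.20 M | 0.16 M | 0.24 M | 30 mM | run made earlier |  |
| Friday's | 0.20 M | 0.16 M | 0.24 M | 10 mM | run made earlier |  |
| dawn | 0.20 M | 0.160 M | 0.240 M | 20 mM |  | 10 h |
| summer | 0.20 M | 0.160 M | 0.360 M | 20 mM |  | 10 h |

| run | time / h | substrate / % | product / % |
|---|---|---|---|
| Saturday's | 0.250 | 76.4 | 13.9 |
| Saturday's | 0.500 | 67.5 | 23.5 |
| Saturday's | 1.00 | 54.6 | 37.0 |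
| Saturday's | 2.00 | 40.7 | 51.8 |
| Saturday's | 4.00 | 27.1 | 67.6 |
| Friday's | 0.333 | 89.7 | 7.2 |
| Friday's | 0.833 | 80.7 | 16.6 |
| Friday's | 1.50 | 70.7 | 25.5 |
| Friday's | 2.50 | 60.7 | 36.7 |
| Friday's | 4.00 | 49.5 | 48.1 |

(each reading ± 0.3 percentage points)

- the numbers in the tables scatter with a standard deviation of 0.3 percentage points
- what has gone from substrate into another species counts as reacted, even if it can come back
- no earlier run changes the charge of scavenger; that part of a forecast is a guess

* part of the substrate that has reacted at the end, dawn
* part of the substrate that has reacted at the end, summer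
* what raising the concentration of scavenger from its lowest to its highest value here does to the part of the substrate that has reacted (changes below 5 percentage points count as none) (no change / it rises / it falls)

- We carry the turnover budget N, which for dawn and summer is 8.00, the coupling partner charged per catalyst charged.
- Main step alone: we assume each turnover spends one substrate and one coupling partner for one product. The coupling partner is then the limiting reagent, and dawn's product stops at 80.0% of the substrate.
- Adding finite speed: we let the unspent budget fall exponentially with a rate constant k. The readings at 4.00 h give k as 0.466 h⁻¹ for Saturday's run and 0.230 h⁻¹ for Friday's. Dawn's catalyst lies midway, so we take 0.348 h⁻¹; that leaves 3.08% of the budget after 10 h and lowers dawn's product to 77.5%.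
- Adding the missing balance: early on it reads 9.70% in Saturday's run and 3.10% in Friday's, a ratio of 3.13 against 3.00 in catalyst, so we read it as substrate held on catalyst, which counts as reacted. Saturday's last gap, 5.30%, scaled to dawn's catalyst adds 3.53%, and our dawn figure becomes 81.1%.
- Adding scavenger: no earlier run changes it, but its lowest charge exceeds the coupling partner's, so we guess that summer matches dawn.
- The forecast says 78% for dawn, 78% for summer and no change, holding that “Partner is only 80% of the charge, so product stops near 80%”; for dawn it stands below our figure.
- Dawn gives 80.0% and summer 80.7%, so the trend is no change, a change of 0.75 percentage points; our dawn figure stands 1.1 points above the result. At 10.0 h, dawn still has 3.3% of its coupling partner free. Its product of 77.1% is 7.71 of the N = 8.00 turnovers, and at 100 h its 80.0% is 8.00.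

    coupling partner + released group ⇌ idle adduct, settled at all times (K = 350 M⁻¹)
    scavenger + released group → scavenged by-product (k = 1.50 M⁻¹ min⁻¹)
    catalyst intermediate C → free catalyst + product (k = 0.460 min⁻¹)
    catalyst intermediate B → released group + catalyst intermediate C (k = 10.0 min⁻¹)
    substrate + free catalyst ⇌ catalyst intermediate A (K = 10.0 M⁻¹, k = 52.0 M⁻¹ min⁻¹)
    coupling partner + catalyst intermediate A → catalyst intermediate B (k = 1.00 M⁻¹ min⁻¹)

- A neighbour flask is summer with 0.064 M of coupling partner, so N falls to 3.20 and product should stop at 32.0% of the substrate.
- The computed neighbour flask has 31.9% product and 37.5% reacted at 10.0 h, with 62.5% still substrate.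

Readings and results stem from a simulated flask with constants of no real substance, noise included.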